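Sunday's run, with twice the capture agent of Wednesday's flask, shows how fast this catalyst starts: over the first 15.0 s substrate goes at 4.96 min⁻¹ per catalyst. By the last interval of Sunday's run that rate has fallen by a factor of 4.59. If the rate followed substrate in proportion, substrate would account for 1.22 of that, and coupling partner, on the same assumption, for 1.08. The remaining factor of 3.49 I put down to catalyst leaving its round and to the first substrate going onto catalyst: at 15.0 s already 2.5 percentage points stands in neither substrate nor target.

in all of them: substrate 0.10 M; free catalyst 5 mol%; temperature 5 °C
- Wednesday's: coupling partner 3 equiv; capture agent 0.010 M; the very flask that is asked about, followed so far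
- Sunday's: coupling partner 3 equiv; capture agent 0.020 M; run made earlier
- flask: coupling partner 3.00 equiv; capture agent 0.0100 M; time 30 min

- Wednesday's (time / min: target / %, substrate / %): 8.00: 47.9, 47.7; 15.0: 54.0, 41.0; 25.0: 57.0, 38.5; 30.0: 56.0, 38.2
- Sunday's (time / s: target / %, substrate / %): 15.0: 3.7, 93.8; 40.0: 8.4, 86.6; 80.0: 13.4, 80.8; 120: 18.3, 77.2

(scatter of a reading: 0.5 percentage points)

- in percentages every species weighs as the substrate in it: one spent catalyst counts as two
- target taken out counts as made
- steps thought possible: coupling partner + free catalyst <-> catalyst intermediate A; substrate + catalyst intermediate A -> catalyst intermediate B; catalyst intermediate B -> by-product + catalyst intermediate C; catalyst intermediate C -> free catalyst + target; 2 catalyst intermediate B -> spent catalyst; catalyst intermediate B + capture agent -> trapped intermediate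
- additions bring no volume worth counting
- the earlier runs do not show what temperature does; that part of a forecast is a guess

- cedar: at 30 min add coupling partner, 50.0 % of the amount charged, then wait 1.0 h
- elm: at 30 min take out 90 % of the target then present, then wait 1.0 h
- birch: at 30 min raise the temperature by 20 K, then wait 1.0 h
- alder: change nothing and wait 1.0 h more
- ash: at 30 min add free catalyst, 100 % of the amount charged, then wait 1.0 h

- target, in percent of the substrate first charged, at 30 min
- which option adds most target ("none" when 2 percentage points or less is all one gets) (cedar / elm / birch / alder / ash / none)
- target present, with what was taken out counted in, in percent of the substrate first charged, after birch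
- target present, with what was taken out counted in, in percent of the substrate first charged, after ash

So count turnovers. In Wednesday's flask, which is the one asked about, the rate per catalyst is 0.191 min⁻¹ between 8.00 min and 15.0 min, then 0.0500 min⁻¹ up to 25.0 min. The last step in substrate, 0.3 points, lies inside the scatter. The slowing has therefore summed to a finite total, the turnover budget: target delivered per catalyst charged before the rate dies, here 11.3 from the last two readings. My reckoning for target at 30 min is 56.5 %.

Sunday's run is still moving, but its last two substrate steps shrink as a series whose tail is 5.9 points. That puts its budget near 4.84, lower by a factor of 2.34 for a factor of 2.00 in capture agent. Between these two runs, which differ in capture agent and share their other charges, the budget estimates go roughly inversely with c(capture agent).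

Of the steps thought possible, none starts from trapped intermediate or spent catalyst, so I expect waiting, adding coupling partner or removing target each to stay under 2 points, and heat is a guess. Fresh catalyst is different: finishing the substrate needs 7.64 turnovers, fewer than one budget. So I expect substrate to become the limiting reagent under ash, and target to head towards the 94.2 % that target and substrate sum to at the last reading of Wednesday's flask, less what the fresh catalyst binds.

The forecast gives 56.7 % (55.8 % to 57.6 %), ash as best, 57 % after birch (55.8 % to 59 %) and 91 % after ash (82 % to 94.5 %), reading that “the catalyst is dead rather than slowed by equilibrium”.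

The flask gives 56.6 %, and ash adds 36 points to reach 92.3 %, while birch ends at 56.9 %.

    coupling partner + free catalyst ⇌ catalyst intermediate A (K = 2.15 M⁻¹, k = 0.744 M⁻¹ s⁻¹, Ea = 55.0 kJ mol⁻¹, ΔH = −56.0 kJ mol⁻¹)
    substrate + catalyst intermediate A → catalyst intermediate B (k = 257 M⁻¹ s⁻¹, Ea = 36.0 kJ mol⁻¹)
    catalyst intermediate B → by-product + catalyst intermediate C (k = 0.139 s⁻¹, Ea = 79.0 kJ mol⁻¹)
    catalyst intermediate C → free catalyst + target (k = 0.232 s⁻¹, Ea = 70.0 kJ mol⁻¹)
    2 catalyst intermediate B → spent catalyst (k = 1.56 M⁻¹ s⁻¹, Ea = 48.0 kJ mol⁻¹)
    catalyst intermediate B + capture agent → trapped intermediate (k = 1.19 M⁻¹ s⁻¹, Ea = 54.0 kJ mol⁻¹)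
    (constants at 5 °C)

In this flask catalyst intermediate B has a half-life of 0.083 min on its forward step alone and 0.97 min against capture agent as charged, so at that charge it goes forward 11.7 times for each time it is trapped. At 30.0 min this flask holds 76.8 % of its catalyst as trapped intermediate and 23.0 % as spent catalyst, and under ash the added catalyst brings 7.15 target per catalyst added, less than the budget of 11.3. Raising capture agent to 0.0110 M moves target at 30 min by 5 points. The neighbour charged with 0.40 M of substrate, at the same 0.0100 M of capture agent, reaches 40.3 % at 30.0 min, a budget of 8.06, with 37.4 % of its catalyst as trapped intermediate and 62.3 % as spent catalyst.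

The numbers in the tables are calculated for substances that don't exist; noise was put on by code.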